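1. Target 22 comes from silyl ether 21 by desilylation. The only ring that is built is the butenolide (O1, C2, C3, C4, C5), closed in the step before the last; the furan ring is bought in furan-3-ylmethanol 1.
2. The lactone carbonyl carbon C2 is cut out as CO (bonds C2–C3 and C2–O1), leaving the acyclic (Z)-β-iodoenone 20. A palladium-catalysed carbonylative (4+1) lactonisation closes the ring and raises the exocyclic (Z)-C5=C1′ bond in the same operation.
3. Enabling feature: C2 is a single carbon at the oxidation level of CO between O1 and the vinylic C3, and C5 is a latent ketone whose neighbour C1′ carries two hydrogens. O1=C5–C4=C3–I is therefore a four-atom partner for CO, and enolisation towards C1′ supplies both the nucleophilic O1 and the ylidene.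
4. 20 comes from ynone 19 (HI addition), 19 from Weinreb amide 16 and the acetylide of 17. The (S)-methyl centre comes from (S)-β-butyrolactone 13, opened with inversion by Grignard reagent 14 under copper catalysis.
5. The (E,E)-chain of 14 comes from geranyl chloride 3 and furan-3-ylmethyl Grignard reagent 4 (dendrolasin 5), SeO2 oxidation of the terminal (E)-methyl group, and a two-carbon extension with tert-butyl acetate 8.

Key step: step 12

Remark: commercial geranyl chloride 3 is taken as the pure (E)-isomer and (S)-β-butyrolactone 13 as enantiopure material.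

Step 1
Reactants: 1 furan-3-ylmethanol
Product: 2 3-(chloromethyl)furan
Conditions: SOCl2, pyridine, Et2O, 0 °C
Reagents that add atoms: thionyl chloride, ClS(Cl)=O
Why: Chlorodehydroxylation of a primary heteroarylmethyl alcohol through its chlorosulfite (SN2), with pyridine keeping free HCl away from the acid-sensitive furan.

Step 2
Reactants: 2 3-(chloromethyl)furan; 3 geranyl chloride ((2E)-1-chloro-3,7-dimethylocta-2,6-diene)
Product: 5 dendrolasin (3-[(3E)-4,8-dimethylnona-3,7-dien-1-yl]furan), via furan-3-ylmethylmagnesium chloride 4 (not isolated)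
Conditions: Mg, THF, 0 °C; then 3, Li2CuCl4 (cat.), THF, 0 °C
Reagents that add atoms: none
Why: Copper-catalysed sp3–sp3 cross-coupling of a Grignard reagent with a primary allylic chloride should occur at the α-carbon (SN2) and leave the (E)-trisubstituted double bond of the geranyl unit untouched.

Step 3
Reactants: 5 dendrolasin
Product: 6 (2E,6E)-9-(furan-3-yl)-2,6-dimethylnona-2,6-dien-1-ol
Conditions: SeO2 (cat.), t-BuOOH, salicylic acid (cat.), CH2Cl2, 0 °C to rt
Reagents that add atoms: selenium dioxide, O=[Se]=O (oxygen carrier); tert-butyl hydroperoxide, CC(C)(C)OO (terminal oxygen source)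
Why: Riley-type allylic oxidation (ene reaction, then [2,3]-sigmatropic shift) should select the (E)-methyl group of the terminal, least hindered isopropylidene unit and so give the (E)-allylic alcohol, under conditions mild enough for a 3-alkylfuran.

Step 4
Reactants: 6 (2E,6E)-9-(furan-3-yl)-2,6-dimethylnona-2,6-dien-1-ol
Product: 7 3-[(3E,7E)-9-bromo-4,8-dimethylnona-3,7-dien-1-yl]furan
Conditions: CBr4, PPh3, CH2Cl2, -20 to 0 °C
Reagents that add atoms: carbon tetrabromide, BrC(Br)(Br)Br
Why: Appel reaction of a primary allylic alcohol under neutral conditions should proceed by SN2 displacement of the oxyphosphonium group without allylic transposition or loss of alkene geometry.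

Step 5
Reactants: 7 3-[(3E,7E)-9-bromo-4,8-dimethylnona-3,7-dien-1-yl]furan; 8 tert-butyl acetate
Product: 10 tert-butyl (4E,8E)-11-(furan-3-yl)-4,8-dimethylundeca-4,8-dienoate, via lithium 1-tert-butoxyethen-1-olate 9 (not isolated)
Conditions: 8, LiN(i-Pr)2, THF, -78 °C; then 7, THF–DMPU, -78 to -20 °C
Reagents that add atoms: none
Why: SN2 alkylation of a lithium ester enolate by a primary allylic bromide, the tert-butyl ester suppressing Claisen self-condensation and the alkene geometry not being touched.

Step 6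
Reactants: 10 tert-butyl (4E,8E)-11-(furan-3-yl)-4,8-dimethylundeca-4,8-dienoate
Product: 11 (4E,8E)-11-(furan-3-yl)-4,8-dimethylundeca-4,8-dien-1-ol
Conditions: LiAlH4, Et2O, 0 °C to rt
Reagents that add atoms: none
Why: Hydride reduction of the ester to the primary alcohol; the furan and the isolated trisubstituted alkenes are inert to LiAlH4.

Step 7
Reactants: 11 (4E,8E)-11-(furan-3-yl)-4,8-dimethylundeca-4,8-dien-1-ol
Product: 12 3-[(3E,7E)-11-bromo-4,8-dimethylundeca-3,7-dien-1-yl]furan
Conditions: CBr4, PPh3, CH2Cl2, 0 °C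
Reagents that add atoms: carbon tetrabromide, BrC(Br)(Br)Br
Why: Appel reaction converts the unhindered primary alcohol into the bromide needed for Grignard formation under neutral conditions.

Step 8
Reactants: 12 3-[(3E,7E)-11-bromo-4,8-dimethylundeca-3,7-dien-1-yl]furan; 13 (S)-β-butyrolactone ((4S)-4-methyloxetan-2-one)
Product: 15 (3S,7E,11E)-14-(furan-3-yl)-3,7,11-trimethyltetradeca-7,11-dienoic acid, via alkylmagnesium bromide 14 (not isolated)
Conditions: Mg, THF, 40 °C; then 13, CuBr·SMe2 (5 mol %), THF–Me2S, -30 to 0 °C; cold 1 M HCl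
Reagents that add atoms: none
Why: Copper-catalysed SN2 opening of the β-lactone at C4 (alkyl–oxygen cleavage) goes with inversion and sets the methyl-bearing centre from the lactone; the descriptor stays S because the CIP ranking of the substituents changes, and monovalent copper suppresses attack at the lactone carbonyl.

Step 9
Reactants: 15 (3S,7E,11E)-14-(furan-3-yl)-3,7,11-trimethyltetradeca-7,11-dienoic acid
Product: 16 (3S,7E,11E)-14-(furan-3-yl)-N-methoxy-N,3,7,11-tetramethyltetradeca-7,11-dienamide
Conditions: MeNHOMe·HCl, EDC·HCl, N-methylmorpholine, DMAP (cat.), CH2Cl2, 0 °C to rt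
Reagents that add atoms: N,O-dimethylhydroxylamine hydrochloride, CNOC.Cl
Why: Carbodiimide amide coupling to the Weinreb amide; the stereocentre is β to the carbonyl and cannot epimerise.

Step 10
Reactants: 16 (3S,7E,11E)-14-(furan-3-yl)-N-methoxy-N,3,7,11-tetramethyltetradeca-7,11-dienamide; 17 tert-butyldimethyl(prop-2-yn-1-yloxy)silane
Product: 19 (6S,10E,14E)-1-{[tert-butyl(dimethyl)silyl]oxy}-17-(furan-3-yl)-6,10,14-trimethylheptadeca-10,14-dien-2-yn-4-one, via lithium acetylide 18 (not isolated)
Conditions: 17, n-BuLi, THF, -78 °C; then 16, -78 to 0 °C; aq NH4Cl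
Reagents that add atoms: none
Why: Weinreb ketone synthesis: the lithium acetylide adds once to give a chelated tetrahedral intermediate that collapses to the ynone only on work-up, so over-addition is avoided.

Step 11
Reactants: 19 (6S,10E,14E)-1-{[tert-butyl(dimethyl)silyl]oxy}-17-(furan-3-yl)-6,10,14-trimethylheptadeca-10,14-dien-2-yn-4-one
Product: 20 (2Z,6S,10E,14E)-1-{[tert-butyl(dimethyl)silyl]oxy}-17-(furan-3-yl)-2-iodo-6,10,14-trimethylheptadeca-2,10,14-trien-4-one
Conditions: NaI, AcOH, MeCN, 0 °C to rt, dark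
Reagents that add atoms: sodium iodide, [Na+].[I-]
Why: Conjugate hydroiodination of the ynone: iodide adds to the β-carbon and the allenol intermediate is protonated anti, which should give the kinetic (Z)-β-iodoenone with iodine cis to the acyl group, a short reaction time in the dark limiting Z-to-E equilibration.

Step 12
Reactants: 20 (2Z,6S,10E,14E)-1-{[tert-butyl(dimethyl)silyl]oxy}-17-(furan-3-yl)-2-iodo-6,10,14-trimethylheptadeca-2,10,14-trien-4-one
Product: 21 (5Z)-3-({[tert-butyl(dimethyl)silyl]oxy}methyl)-5-[(2S,6E,10E)-13-(furan-3-yl)-2,6,10-trimethyltrideca-6,10-dien-1-ylidene]furan-2(5H)-one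
Conditions: PdCl2(PPh3)2 (5 mol %), CO (10 atm), i-Pr2NEt (2 equiv), dry MeCN, 60 °C
Reagents that add atoms: carbon monoxide, [C-]#[O+]
Why: Zerovalent palladium, formed in situ from the divalent precatalyst, inserts into the C3–I bond with retention, CO migratory insertion makes the C2–C3 bond, and the acylpalladium held cis to the C5 ketone is captured by the C5 enol oxygen while the amine removes one C1′ hydrogen, releasing the lactone and zerovalent palladium. The closest known reaction type is the palladium-catalysed carbonylative lactonisation of (Z)-β-iodoenones and of o-halogenoaryl ketones with O-enolate trapping of the acylpalladium, formally a (4+1) annulation of the O1=C5–C4=C3 unit with CO. The butenolide ring is closed at C2 in this single operation, C2–C3 by CO insertion and then O1–C2 by a 5-exo-trig acyl substitution. No new stereocentre is formed; the new stereo-element is the exocyclic C5=C1′ bond, which should come out Z because the E arrangement would press the side chain against C4–H (A1,3 strain) and the Z-ylidene butenolide is also the thermodynamic isomer, while the C2′ centre is not acidic towards the amine and is kept. The step needs the acylpalladium cis to the ketone (secured by the Z-iodoenone and stereoretentive oxidative addition and insertion), O- rather than C-trapping (only O gives a five-membered ring) and no competing nucleophile (dry medium, hindered base, hydroxyl masked as silyl ether so that no β-lactone can form). Any E-iodoenone formed on the way can re-enter through iodide addition–elimination, since the released iodide stays in solution.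

Step 13
Reactants: 21 (5Z)-3-({[tert-butyl(dimethyl)silyl]oxy}methyl)-5-[(2S,6E,10E)-13-(furan-3-yl)-2,6,10-trimethyltrideca-6,10-dien-1-ylidene]furan-2(5H)-one
Product: 22 (5Z)-5-[(2S,6E,10E)-13-(furan-3-yl)-2,6,10-trimethyltrideca-6,10-dien-1-ylidene]-3-(hydroxymethyl)furan-2(5H)-one
Conditions: HF·pyridine, pyridine, THF, 0 °C to rt
Reagents that add atoms: none
Why: Fluoride cleavage of the primary silyl ether under buffered, non-basic conditions should leave the base-sensitive ylidene butenolide, the furan and the stereocentre untouched.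

Compound list
1 | furan-3-ylmethanol | OCc1ccoc1 | starting material
2 | 3-(chloromethyl)furan | ClCc1ccoc1 | intermediate
3 | geranyl chloride, (2E)-1-chloro-3,7-dimethylocta-2,6-diene | CC(C)=CCC/C(C)=C/CCl | starting material
4 | (furan-3-ylmethyl)magnesium chloride | Cl[Mg]Cc1ccoc1 | intermediate
5 | dendrolasin, 3-[(3E)-4,8-dimethylnona-3,7-dien-1-yl]furan | C/C(=C\CCc1ccoc1)CCC=C(C)C | intermediate
6 | (2E,6E)-9-(furan-3-yl)-2,6-dimethylnona-2,6-dien-1-ol | C/C(=C\CCc1ccoc1)CC/C=C(\C)CO | intermediate
7 | 3-[(3E,7E)-9-bromo-4,8-dimethylnona-3,7-dien-1-yl]furan | C/C(=C\CCc1ccoc1)CC/C=C(\C)CBr | intermediate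
8 | tert-butyl acetate | CC(=O)OC(C)(C)C | starting material
9 | lithium 1-tert-butoxyethen-1-olate (lithium enolate of 8) | [Li]OC(=C)OC(C)(C)C | intermediate
10 | tert-butyl (4E,8E)-11-(furan-3-yl)-4,8-dimethylundeca-4,8-dienoate | C/C(=C\CCc1ccoc1)CC/C=C(\C)CCC(=O)OC(C)(C)C | intermediate
11 | (4E,8E)-11-(furan-3-yl)-4,8-dimethylundeca-4,8-dien-1-ol | C/C(=C\CCc1ccoc1)CC/C=C(\C)CCCO | intermediate
12 | 3-[(3E,7E)-11-bromo-4,8-dimethylundeca-3,7-dien-1-yl]furan | C/C(=C\CCc1ccoc1)CC/C=C(\C)CCCBr | intermediate
13 | (S)-β-butyrolactone, (4S)-4-methyloxetan-2-one | C[C@H]1CC(=O)O1 | starting material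
14 | [(4E,8E)-11-(furan-3-yl)-4,8-dimethylundeca-4,8-dien-1-yl]magnesium bromide | C/C(=C\CCc1ccoc1)CC/C=C(\C)CCC[Mg]Br | intermediate
15 | (3S,7E,11E)-14-(furan-3-yl)-3,7,11-trimethyltetradeca-7,11-dienoic acid | C/C(=C\CCc1ccoc1)CC/C=C(\C)CCC[C@H](C)CC(=O)O | intermediate
16 | (3S,7E,11E)-14-(furan-3-yl)-N-methoxy-N,3,7,11-tetramethyltetradeca-7,11-dienamide | C/C(=C\CCc1ccoc1)CC/C=C(\C)CCC[C@H](C)CC(=O)N(C)OC | intermediate
17 | tert-butyldimethyl(prop-2-yn-1-yloxy)silane | C#CCO[Si](C)(C)C(C)(C)C | starting material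
18 | lithium 3-{[tert-butyl(dimethyl)silyl]oxy}prop-1-yn-1-ide (lithium acetylide of 17) | [Li]C#CCO[Si](C)(C)C(C)(C)C | intermediate
19 | (6S,10E,14E)-1-{[tert-butyl(dimethyl)silyl]oxy}-17-(furan-3-yl)-6,10,14-trimethylheptadeca-10,14-dien-2-yn-4-one | C/C(=C\CCc1ccoc1)CC/C=C(\C)CCC[C@H](C)CC(=O)C#CCO[Si](C)(C)C(C)(C)C | intermediate
20 | (2Z,6S,10E,14E)-1-{[tert-butyl(dimethyl)silyl]oxy}-17-(furan-3-yl)-2-iodo-6,10,14-trimethylheptadeca-2,10,14-trien-4-one | C/C(=C\CCc1ccoc1)CC/C=C(\C)CCC[C@H](C)CC(=O)/C=C(\I)CO[Si](C)(C)C(C)(C)C | intermediate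
21 | (5Z)-3-({[tert-butyl(dimethyl)silyl]oxy}methyl)-5-[(2S,6E,10E)-13-(furan-3-yl)-2,6,10-trimethyltrideca-6,10-dien-1-ylidene]furan-2(5H)-one | C/C(=C\CCc1ccoc1)CC/C=C(\C)CCC[C@H](C)/C=C1/C=C(CO[Si](C)(C)C(C)(C)C)C(=O)O1 | intermediate
22 | (5Z)-5-[(2S,6E,10E)-13-(furan-3-yl)-2,6,10-trimethyltrideca-6,10-dien-1-ylidene]-3-(hydroxymethyl)furan-2(5H)-one | C/C(=C\CCc1ccoc1)CC/C=C(\C)CCC[C@H](C)/C=C1/C=C(CO)C(=O)O1 | target

Total step count: 13. Longest linear sequence: 13 steps (1 to 22).

Steps most likely to fail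

Step 12. The acylpalladium intermediate may be diverted (protonolysis or reductive coupling of the palladium-bound oxa-allyl species, or decarbonylation). The iodoenone may also isomerise from Z to E faster than it is consumed, or the amine may add to C3 and displace iodide. Fallback, setting out from 20 and coming back at 21: palladium-catalysed methoxycarbonylation (PdCl2(PPh3)2, CO 1 atm, MeOH, i-Pr2NEt, DMF, rt) should give methyl (2Z,6S,10E,14E)-2-({[tert-butyl(dimethyl)silyl]oxy}methyl)-17-(furan-3-yl)-6,10,14-trimethyl-4-oxoheptadeca-2,10,14-trienoate F1. Saponification (LiOH, THF–H2O, 0 °C) should give the Z-keto acid as its ring tautomer, 3-({[tert-butyl(dimethyl)silyl]oxy}methyl)-5-[(2S,6E,10E)-13-(furan-3-yl)-2,6,10-trimethyltrideca-6,10-dien-1-yl]-5-hydroxyfuran-2(5H)-one F2 (both C5 epimers). Dehydration (MeSO2Cl, NEt3, CH2Cl2, 0 °C) should then give 21. In this variant the ring is closed at O1–C5 and the ylidene is made by a separate elimination.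

Step 3. The ene step may show poor site selectivity between the terminal and the internal trisubstituted alkene, the alcohol may be over-oxidised to the enal, and the furan ring may be degraded oxidatively. Fallback, setting out from 2 (through its Grignard reagent 4) and coming back at 6: the oxidation is done before the furan is present. Commercial geranyl acetate, whose acetate deactivates the nearer double bond, is oxidised (SeO2 cat., t-BuOOH, CH2Cl2) to (2E,6E)-8-hydroxy-3,7-dimethylocta-2,6-dien-1-yl acetate F3. Silylation (t-BuMe2SiCl, imidazole, DMF) should give (2E,6E)-8-{[tert-butyl(dimethyl)silyl]oxy}-3,7-dimethylocta-2,6-dien-1-yl acetate F4, and methanolysis (K2CO3, MeOH) should give (2E,6E)-8-{[tert-butyl(dimethyl)silyl]oxy}-3,7-dimethylocta-2,6-dien-1-ol F5. MeSO2Cl, LiCl, 2,4,6-collidine in DMF at 0 °C should give tert-butyl{[(2E,6E)-8-chloro-2,6-dimethylocta-2,6-dien-1-yl]oxy}dimethylsilane F6. Li2CuCl4-catalysed coupling with 4 should give tert-butyl{[(2E,6E)-9-(furan-3-yl)-2,6-dimethylnona-2,6-dien-1-yl]oxy}dimethylsilane F7, and Bu4NF in THF should release 6.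

Step 8. The Grignard reagent may attack the lactone carbonyl (acyl–oxygen cleavage) in competition with the SN2 opening, and Wurtz-type homocoupling may occur while the Grignard reagent is formed. Fallback, setting out from 12 (through its Grignard reagent 14) and coming back at 15: the centre is set by auxiliary-controlled conjugate addition instead of substitution at a chiral electrophile. Commercial (4S)-4-phenyl-1,3-oxazolidin-2-one is N-acylated ((E)-but-2-enoyl chloride, n-BuLi, THF, -78 °C) to (4S)-3-[(2E)-but-2-enoyl]-4-phenyl-1,3-oxazolidin-2-one F8. Reagent 14 with CuBr·SMe2 (THF–Me2S, -20 °C) should add to the β-carbon anti to the phenyl group of the magnesium-chelated s-cis imide, giving (4S)-3-[(3S,7E,11E)-14-(furan-3-yl)-3,7,11-trimethyltetradeca-7,11-dienoyl]-4-phenyl-1,3-oxazolidin-2-one F9. LiOH, H2O2 in THF–H2O at 0 °C should release acid 15.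

Further compounds
F1 | step 12 | methyl (2Z,6S,10E,14E)-2-({[tert-butyl(dimethyl)silyl]oxy}methyl)-17-(furan-3-yl)-6,10,14-trimethyl-4-oxoheptadeca-2,10,14-trienoate | C/C(=C\CCc1ccoc1)CC/C=C(\C)CCC[C@H](C)CC(=O)/C=C(\C(=O)OC)CO[Si](C)(C)C(C)(C)C
F2 | step 12 | 3-({[tert-butyl(dimethyl)silyl]oxy}methyl)-5-[(2S,6E,10E)-13-(furan-3-yl)-2,6,10-trimethyltrideca-6,10-dien-1-yl]-5-hydroxyfuran-2(5H)-one (both C5 epimers) | C/C(=C\CCc1ccoc1)CC/C=C(\C)CCC[C@H](C)CC1(O)C=C(CO[Si](C)(C)C(C)(C)C)C(=O)O1
F3 | step 3 | (2E,6E)-8-hydroxy-3,7-dimethylocta-2,6-dien-1-yl acetate | CC(=O)OC/C=C(\C)CC/C=C(\C)CO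
F4 | step 3 | (2E,6E)-8-{[tert-butyl(dimethyl)silyl]oxy}-3,7-dimethylocta-2,6-dien-1-yl acetate | CC(=O)OC/C=C(\C)CC/C=C(\C)CO[Si](C)(C)C(C)(C)C
F5 | step 3 | (2E,6E)-8-{[tert-butyl(dimethyl)silyl]oxy}-3,7-dimethylocta-2,6-dien-1-ol | OC/C=C(\C)CC/C=C(\C)CO[Si](C)(C)C(C)(C)C
F6 | step 3 | tert-butyl{[(2E,6E)-8-chloro-2,6-dimethylocta-2,6-dien-1-yl]oxy}dimethylsilane | ClC/C=C(\C)CC/C=C(\C)CO[Si](C)(C)C(C)(C)C
F7 | step 3 | tert-butyl{[(2E,6E)-9-(furan-3-yl)-2,6-dimethylnona-2,6-dien-1-yl]oxy}dimethylsilane | C/C(=C\CCc1ccoc1)CC/C=C(\C)CO[Si](C)(C)C(C)(C)C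
F8 | step 8 | (4S)-3-[(2E)-but-2-enoyl]-4-phenyl-1,3-oxazolidin-2-one | C/C=C/C(=O)N1[C@@H](c2ccccc2)COC1=O
F9 | step 8 | (4S)-3-[(3S,7E,11E)-14-(furan-3-yl)-3,7,11-trimethyltetradeca-7,11-dienoyl]-4-phenyl-1,3-oxazolidin-2-one | C/C(=C\CCc1ccoc1)CC/C=C(\C)CCC[C@H](C)CC(=O)N1[C@@H](c2ccccc2)COC1=O
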